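## Retrosynthetic overview

1. The target is opened back to a 3-substituted 4,7-dihydroxycoumarin: the ketone CH2 is coumarin C3, the resorcinol ring and both phenols come from the coumarin, and the lactone carbonyl leaves as CO2.
2. That coumarin comes from an enantioselective [3,3] Claisen rearrangement of the 4-O-allyl coumarin ether under a chiral hydrogen-bond-donor organocatalyst; this forms the C–C bond, the vinyl group and the quaternary stereocentre (the new step).
3. The ether comes from Mitsunobu O-alkylation of 4,7-dihydroxycoumarin with a (2E,6E)-furyl dienol.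
4. The dienol comes from geranyl acetate by E-selective allylic oxidation at C8, bromination and allyl–furyl cross-coupling with a 4-methylfuran-2-yl boronate.
5. No ring is built: the benzene ring (as the coumarin) and the furan are bought, and the pyranone ring is a temporary tether that is opened in the last step.

Assumption: the furylboronic ester of step 3 is bought as a catalogue building block, and the catalyst enantiomer that favours Si-face attack in step 5 is assigned by a test reaction.

## Route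

Step 1
Reactants: 1 geranyl acetate, (2E)-3,7-dimethylocta-2,6-dien-1-yl acetate
Product: 2 (2E,6E)-8-hydroxy-3,7-dimethylocta-2,6-dien-1-yl acetate
Conditions: SeO2 (0.1 equiv), t-BuOOH (70% aq., 3 equiv), salicylic acid (0.1 equiv), CH2Cl2, rt, 30 h
Reagents that add atoms: tert-butyl hydroperoxide, CC(C)(C)OO
Why: SeO2/t-BuOOH allylic oxidation (ene reaction then [2,3]-sigmatropic shift) attacks the (E)-methyl of the electron-rich 6,7-alkene, the 2,3-alkene being deactivated by the allylic acetate, and the cyclic shift keeps the 6E geometry.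

Step 2
Reactants: 2 (2E,6E)-8-hydroxy-3,7-dimethylocta-2,6-dien-1-yl acetate
Product: 3 (2E,6E)-8-bromo-3,7-dimethylocta-2,6-dien-1-yl acetate
Conditions: CBr4, PPh3, CH2Cl2, 0 °C, 1 h
Reagents that add atoms: carbon tetrabromide, BrC(Br)(Br)Br
Why: Appel bromination of the primary allylic alcohol goes by SN2 at 0 °C without allylic transposition and leaves the acetate and both E alkenes untouched.

Step 3
Reactants: 3 (2E,6E)-8-bromo-3,7-dimethylocta-2,6-dien-1-yl acetate; 4 4,4,5,5-tetramethyl-2-(4-methylfuran-2-yl)-1,3,2-dioxaborolane (1.3 equiv)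
Product: 6 (2E,6E)-3,7-dimethyl-8-(4-methylfuran-2-yl)octa-2,6-dien-1-ol, via dienyl acetate 5 (not isolated)
Conditions: Pd(PPh3)4 (3 mol%), K2CO3 (3 equiv), THF/H2O 9:1, 40 °C, 4 h; then MeOH, rt, 3 h
Reagents that add atoms: none
Why: Suzuki–Miyaura allyl–heteroaryl coupling, in which zerovalent palladium adds to the allylic bromide much faster than to the allylic acetate and the furyl group goes to the unhindered CH2 end of the syn π-allyl so the 6E alkene is kept; K2CO3/MeOH then transesterifies the acetate in the same flask.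

Step 4
Reactants: 6 (2E,6E)-3,7-dimethyl-8-(4-methylfuran-2-yl)octa-2,6-dien-1-ol; 7 4,7-dihydroxy-2H-chromen-2-one (1.3 equiv)
Product: 8 4-{[(2E,6E)-3,7-dimethyl-8-(4-methylfuran-2-yl)octa-2,6-dien-1-yl]oxy}-7-hydroxy-2H-chromen-2-one
Conditions: PPh3, diisopropyl azodicarboxylate (added last, dropwise), THF, 0 °C → rt
Reagents that add atoms: none
Why: Mitsunobu etherification, in which the vinylogous-acid 4-OH (pKa about 4–5) is deprotonated in preference to the 7-OH (pKa about 8–9) and its oxygen displaces the alkoxyphosphonium at the primary allylic carbon by SN2, keeping the 2E geometry.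

Step 5
Reactants: 8 4-{[(2E,6E)-3,7-dimethyl-8-(4-methylfuran-2-yl)octa-2,6-dien-1-yl]oxy}-7-hydroxy-2H-chromen-2-one
Product: 9 3-[(3S,6E)-3,7-dimethyl-8-(4-methylfuran-2-yl)octa-1,6-dien-3-yl]-4,7-dihydroxy-2H-chromen-2-one
Conditions: N,N′-bis[trans-2-(2-methyl-5-phenyl-1H-pyrrol-1-yl)cyclohexyl]guanidinium tetrakis[3,5-bis(trifluoromethyl)phenyl]borate (20 mol%, the enantiomer that delivers (3S)-9), toluene, 40 °C, 72 h; crude product taken on without acidic silica
Reagents that add atoms: none
Why: Proposed new method: an enantioselective Claisen rearrangement ([3,3]-sigmatropic shift) of a 4-(allyloxy)coumarin under a chiral guanidinium hydrogen-bond donor – the transition state is strongly polarised towards a 3,3-dialkylallyl cation and the very stable 4-oxidocoumarin, so the cationic N–H pair bound to the ether/lactone oxygens should lower the barrier well below the thermal one (about 130 °C), while the aryl-pyrrole arms hold the allyl fragment by cation–π contact so that coumarin C3 bonds to the Si face of C3′ of the (2E)-allyl unit and sets the quaternary centre as S (coumarin C3 stays trigonal, so this face choice alone fixes the configuration); the closest known reaction type is the guanidinium-catalysed enantioselective Claisen rearrangement of ester-substituted allyl vinyl ethers and O-allyl β-ketoesters, together with the uncatalysed thermal Claisen rearrangement of 4-allyloxycoumarins.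

Step 6
Reactants: 9 3-[(3S,6E)-3,7-dimethyl-8-(4-methylfuran-2-yl)octa-1,6-dien-3-yl]-4,7-dihydroxy-2H-chromen-2-one
Product: 11 (3R,6E)-1-(2,4-dihydroxyphenyl)-3-ethenyl-3,7-dimethyl-8-(4-methylfuran-2-yl)oct-6-en-1-one, via β-keto acid 10 (not isolated)
Conditions: 2 M NaOH, EtOH/H2O 1:1, reflux, Ar, 6 h; then 2 M HCl to pH 4, 40 °C
Reagents that add atoms: none
Why: Alkaline lactone hydrolysis followed by decarboxylation of the β-keto acid (the classical ketonic cleavage of 3-alkyl-4-hydroxycoumarins) turns coumarin C3 into the ketone CH2; the quaternary centre has no α-hydrogen and cannot epimerise, so S in 9 becomes R in 11 only through the change in substituent priorities.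

## Compound list

1 | geranyl acetate, (2E)-3,7-dimethylocta-2,6-dien-1-yl acetate | CC(C)=CCC/C(C)=C/COC(C)=O | starting material
2 | (2E,6E)-8-hydroxy-3,7-dimethylocta-2,6-dien-1-yl acetate | OC/C(C)=C/CC/C(C)=C/COC(C)=O | intermediate
3 | (2E,6E)-8-bromo-3,7-dimethylocta-2,6-dien-1-yl acetate | BrC/C(C)=C/CC/C(C)=C/COC(C)=O | intermediate
4 | 4,4,5,5-tetramethyl-2-(4-methylfuran-2-yl)-1,3,2-dioxaborolane | Cc1coc(B2OC(C)(C)C(C)(C)O2)c1 | starting material
5 | (2E,6E)-3,7-dimethyl-8-(4-methylfuran-2-yl)octa-2,6-dien-1-yl acetate | Cc1coc(C/C(C)=C/CC/C(C)=C/COC(C)=O)c1 | intermediate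
6 | (2E,6E)-3,7-dimethyl-8-(4-methylfuran-2-yl)octa-2,6-dien-1-ol | Cc1coc(C/C(C)=C/CC/C(C)=C/CO)c1 | intermediate
7 | 4,7-dihydroxy-2H-chromen-2-one | O=c1cc(O)c2ccc(O)cc2o1 | starting material
8 | 4-{[(2E,6E)-3,7-dimethyl-8-(4-methylfuran-2-yl)octa-2,6-dien-1-yl]oxy}-7-hydroxy-2H-chromen-2-one | Cc1coc(C/C(C)=C/CC/C(C)=C/COc2cc(=O)oc3cc(O)ccc23)c1 | intermediate
9 | 3-[(3S,6E)-3,7-dimethyl-8-(4-methylfuran-2-yl)octa-1,6-dien-3-yl]-4,7-dihydroxy-2H-chromen-2-one | C=C[C@](C)(CC/C=C(\C)Cc1cc(C)co1)c1c(O)c2ccc(O)cc2oc1=O | intermediate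
10 | (3S,6E)-2-(2,4-dihydroxybenzoyl)-3-ethenyl-3,7-dimethyl-8-(4-methylfuran-2-yl)oct-6-enoic acid (both C2 epimers) | C=C[C@](C)(CC/C=C(\C)Cc1cc(C)co1)C(C(=O)O)C(=O)c1ccc(O)cc1O | intermediate
11 | (3R,6E)-1-(2,4-dihydroxyphenyl)-3-ethenyl-3,7-dimethyl-8-(4-methylfuran-2-yl)oct-6-en-1-one | C=C[C@](C)(CC/C=C(\C)Cc1cc(C)co1)CC(=O)c1ccc(O)cc1O | target

## Summary and risks

Total step count: 6. Longest linear sequence: 6 steps (1 → 2 → 3 → 6 → 8 → 9 → 11).

**Step 5 (the new Claisen step).** In 8 the lactone carbonyl is held anti to the ether oxygen, so the two-point binding available to the known ester substrates is missing. The catalyst may therefore give too little acceleration or selectivity, an ion-pair pathway may erode the ee, and acidic 9 can cyclise onto its vinyl group.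

The fallback uses known chemistry, sets out from 6 and comes back at 11. Alcohol 6 is phosphorylated (ClP(O)(OEt)2, Et3N, 4-(dimethylamino)pyridine) to diethyl (2E,6E)-3,7-dimethyl-8-(4-methylfuran-2-yl)octa-2,6-dien-1-yl phosphate F1. Commercial 2,4-dihydroxybenzaldehyde is silylated (i-Pr3SiCl, imidazole) to 2,4-bis[(triisopropylsilyl)oxy]benzaldehyde F2 and homologated with Me3SiC(Li)N2 (Colvin rearrangement) to 1-ethynyl-2,4-bis[(triisopropylsilyl)oxy]benzene F3. i-Bu2AlH with catalytic Et3N converts F3 in solution into ({2,4-bis[(triisopropylsilyl)oxy]phenyl}ethynyl)diisobutylaluminium F4. F4 and F1 are joined by the established copper-catalysed enantioselective SN2′ allylic substitution of E-trisubstituted allylic phosphates with alkynylaluminium reagents. The catalyst is CuCl2·2H2O with the chiral sulfonate-bearing carbene precursor 2-[trans-3-(2,6-diisopropylphenyl)-4,5-diphenyl-4,5-dihydro-1H-imidazol-3-ium-1-yl]benzenesulfonate, as whichever enantiomer gives the S product (THF, −15 °C). This gives the 1,4-enyne (3S,6E)-1-{2,4-bis[(triisopropylsilyl)oxy]phenyl}-3-ethenyl-3,7-dimethyl-8-(4-methylfuran-2-yl)oct-6-en-1-yne F5 with the quaternary centre in place. Gold-catalysed hydration (Ph3PAuNTf2, wet 1,4-dioxane, 50 °C; water adds at the aryl-bound alkyne carbon) gives (3R,6E)-1-{2,4-bis[(triisopropylsilyl)oxy]phenyl}-3-ethenyl-3,7-dimethyl-8-(4-methylfuran-2-yl)oct-6-en-1-one F6. Bu4NF (THF, 0 °C) removes both silyl groups to give 11.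

**Step 4 (Mitsunobu).** The 7-OH may also be alkylated once the 4-OH is consumed, and the ambident 4-oxidocoumarin can give some 2-alkoxychromone or C3-alkylated product.

The fallback differentiates the two hydroxyls by protection instead of by acidity; it sets out from 7 and comes back at 8. Compound 7 is silylated through its dianion (NaH, 2 equiv; t-BuMe2SiCl, 1 equiv, DMF; the phenoxide, not the delocalised 4-oxido group, takes the silyl group) to 7-[(tert-butyldimethylsilyl)oxy]-4-hydroxy-2H-chromen-2-one F7. Mitsunobu coupling of F7 with 6 (PPh3, diisopropyl azodicarboxylate, THF) gives 7-[(tert-butyldimethylsilyl)oxy]-4-{[(2E,6E)-3,7-dimethyl-8-(4-methylfuran-2-yl)octa-2,6-dien-1-yl]oxy}-2H-chromen-2-one F8, a non-polar compound that is easily purified. Bu4NF buffered with AcOH (THF, 0 °C) frees the phenol to give 8.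

**Step 3 (allyl–furyl coupling).** The 2-furylboronate can protodeboronate under aqueous base, the distal allylic acetate can ionise on palladium, and some branched (SN2′-type) product can form.

The fallback builds the furan instead of coupling it; it sets out from 3 and comes back at 6. Commercial 3-methylfuran-2(5H)-one is silylated (Me3SiOTf, Et3N) to trimethyl[(3-methylfuran-2-yl)oxy]silane F9. Silver trifluoroacetate (AgOCOCF3, CH2Cl2, −78 °C) promotes γ-alkylation of F9 by bromide 3 to the butenolide (2E,6E)-3,7-dimethyl-8-(4-methyl-5-oxo-2,5-dihydrofuran-2-yl)octa-2,6-dien-1-yl acetate F10. Excess i-Bu2AlH (CH2Cl2, −78 °C) reduces the lactone to the lactol 5-[(2E,6E)-8-hydroxy-2,6-dimethylocta-2,6-dien-1-yl]-3-methyl-2,5-dihydrofuran-2-ol F11 and cleaves the acetate at the same time. A mildly acidic work-up (aqueous citric acid) dehydrates the lactol to the furan, giving 6 with the methyl group fixed at C4 of the furan by construction.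

Further compounds
F1 | step 5 | diethyl (2E,6E)-3,7-dimethyl-8-(4-methylfuran-2-yl)octa-2,6-dien-1-yl phosphate | Cc1coc(C/C(C)=C/CC/C(C)=C/COP(=O)(OCC)OCC)c1
F2 | step 5 | 2,4-bis[(triisopropylsilyl)oxy]benzaldehyde | O=Cc1ccc(O[Si](C(C)C)(C(C)C)C(C)C)cc1O[Si](C(C)C)(C(C)C)C(C)C
F3 | step 5 | 1-ethynyl-2,4-bis[(triisopropylsilyl)oxy]benzene | C#Cc1ccc(O[Si](C(C)C)(C(C)C)C(C)C)cc1O[Si](C(C)C)(C(C)C)C(C)C
F4 | step 5 | ({2,4-bis[(triisopropylsilyl)oxy]phenyl}ethynyl)diisobutylaluminium | CC(C)C[Al](CC(C)C)C#Cc1ccc(O[Si](C(C)C)(C(C)C)C(C)C)cc1O[Si](C(C)C)(C(C)C)C(C)C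
F5 | step 5 | (3S,6E)-1-{2,4-bis[(triisopropylsilyl)oxy]phenyl}-3-ethenyl-3,7-dimethyl-8-(4-methylfuran-2-yl)oct-6-en-1-yne | C=C[C@](C)(CC/C=C(\C)Cc1cc(C)co1)C#Cc1ccc(O[Si](C(C)C)(C(C)C)C(C)C)cc1O[Si](C(C)C)(C(C)C)C(C)C
F6 | step 5 | (3R,6E)-1-{2,4-bis[(triisopropylsilyl)oxy]phenyl}-3-ethenyl-3,7-dimethyl-8-(4-methylfuran-2-yl)oct-6-en-1-one | C=C[C@](C)(CC/C=C(\C)Cc1cc(C)co1)CC(=O)c1ccc(O[Si](C(C)C)(C(C)C)C(C)C)cc1O[Si](C(C)C)(C(C)C)C(C)C
F7 | step 4 | 7-[(tert-butyldimethylsilyl)oxy]-4-hydroxy-2H-chromen-2-one | O=c1cc(O)c2ccc(O[Si](C)(C)C(C)(C)C)cc2o1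
F8 | step 4 | 7-[(tert-butyldimethylsilyl)oxy]-4-{[(2E,6E)-3,7-dimethyl-8-(4-methylfuran-2-yl)octa-2,6-dien-1-yl]oxy}-2H-chromen-2-one | Cc1coc(C/C(C)=C/CC/C(C)=C/COc2cc(=O)oc3cc(O[Si](C)(C)C(C)(C)C)ccc23)c1
F9 | step 3 | trimethyl[(3-methylfuran-2-yl)oxy]silane | Cc1ccoc1O[Si](C)(C)C
F10 | step 3 | (2E,6E)-3,7-dimethyl-8-(4-methyl-5-oxo-2,5-dihydrofuran-2-yl)octa-2,6-dien-1-yl acetate (racemic at the ring carbon) | CC1=CC(C/C(C)=C/CC/C(C)=C/COC(C)=O)OC1=O
F11 | step 3 | 5-[(2E,6E)-8-hydroxy-2,6-dimethylocta-2,6-dien-1-yl]-3-methyl-2,5-dihydrofuran-2-ol (mixture of stereoisomers) | CC1=CC(C/C(C)=C/CC/C(C)=C/CO)OC1O
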